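How much of the charged substrate stands as product, dissolved and crystals together, after 3.0 min, and does changing the solubility or the dissolution coefficient of the crystals add to it?

    substrate ⇌ intermediate A (K1 = 2.9, k1 = 0.015 s⁻¹)
    crystals ⇌ product, rate k2*(cs2 - [product]) while solid is left; crystals form when [product] > cs2 (cs2 = 0.27 M, k2 = 2.1 s⁻¹)
    intermediate A ⇌ intermediate B (K3 = 0.32, k3 = 0.0062 s⁻¹)
    intermediate A → product (k4 = 0.13 s⁻¹)

substrate 0.40 M; time 3.0 min

- amount of product and crystals together at 3.0 min, in percent of the substrate charged
- the change that raises the amount of product and crystals together at 3.0 min, in percent of the substrate charged most ("none" if none brings more than 2 percentage points) (zeta / epsilon / none)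
- amount of product and crystals together at 3.0 min, in percent of the substrate charged, after zeta

- zeta: doubling the solubility in step 2, all else as stated
- epsilon: doubling the dissolution coefficient of step 2, all else as stated

- what is said of product includes crystals
- crystals is a solid; its amount is given per volume of the solution
- run time (flask): 3.0 min

You can reckon this by hand from the balance of the substrate, which is the one species charged. What enters intermediate A goes on to product at 0.13 s⁻¹ or returns at 0.00517 s⁻¹, the forward constant of the first step over its equilibrium constant, so the share φ that goes on is

φ = 96.2%

The first step is the rate-limiting step, its 0.015 s⁻¹ being slower than the 0.13 s⁻¹ that clears intermediate A, so I let substrate fall as one first-order pool with a through-constant k_eff, the forward constant times φ, which comes to 0.0144 s⁻¹: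

substrate left = exp(−k_eff t) = 7.45%

Late in the run I let intermediate A fall with that pool, so its balance gives

intermediate A = substrate × 0.015 s⁻¹ / (0.13 s⁻¹ + 0.00517 s⁻¹ − 0.0144 s⁻¹) = 0.926%

Setting intermediate B at 0.32 times that gives 0.296%, and the remainder, 91.3%, is my first number. Step four runs one way, with no product in its rate, and the crystal step merely trades dissolved product for crystals, which the sum counts together, so I expect neither change to gain anything.

The weak link is intermediate B. It returns at 0.0194 s⁻¹, faster than the pool falls but by a factor of just 1.35, so it trails. With g = 0.00495 s⁻¹,

intermediate B / intermediate A = (0.0062 s⁻¹ / g)(1 − exp(−g t)) = 0.739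

That gives 0.684% of intermediate B and a total of 90.9%.

The forecast, 0.10 percentage points below mine, gives 90.8% (from 89.5% to 92%), none as the best change and 90.8% after zeta, holding that moving material between product in solution and crystals “leaves their total unchanged”.

The flask gives 90.8%, with none as the best change and 90.8% after zeta. Substrate stands at 7.5% at 3.00 min, against the 7.45% reckoned from k_eff. For 6.00 min, k_eff gives 0.561% of substrate, and the flask then holds 99.3% of product and crystals.

Read the same flask at 80 s: k_eff gives 31.6% of substrate. The computed flask has 32% left, with 63.1% as product and crystals.

The rate constants are those of an exercise.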